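The numbers in the tables stem from a simulated flask with made-up constants, noise included.

Wednesday's flask and Saturday's differ in temperature, −20 °C against 10 °C, and each stands for 40 h, so I count how many half-times of the starting material fit into that time.

| flask | starting material | partner | free catalyst | added ligand | temperature | remark | time |
|---|---|---|---|---|---|---|---|
| eta | 0.22 M | 0.22 M | 2.6 mM | 7.5 mM | −12 °C | run made earlier |  |
| epsilon | 0.22 M | 0.22 M | 2.6 mM | 11 mM | 4 °C | run made earlier |  |
| delta | 0.11 M | 0.22 M | 2.6 mM | 15 mM | −12 °C | run made earlier |  |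
| Wednesday's | 0.22 M | 0.220 M | 2.6 mM | 15 mM | −20 °C |  | 40 h |
| Saturday's | 0.22 M | 0.220 M | 2.6 mM | 15 mM | 10 °C |  | 40 h |

| run | time / h | target / % | starting material / % |
|---|---|---|---|
| eta | 3.00 | 9.1 | 88.4 |
| eta | 5.00 | 17.7 | 81.7 |
| eta | 8.00 | 26.3 | 73.2 |
| eta | 12.0 | 40.4 | 61.6 |
| eta | 15.0 | 46.3 | 52.0 |
| eta | 25.0 | 68.5 | 29.8 |
| eta | 40.0 | 89.0 | 11.8 |
| epsilon | 0.667 | 14.4 | 88.9 |
| epsilon | 2.00 | 32.8 | 64.7 |
| epsilon | 4.00 | 58.4 | 40.8 |
| epsilon | 5.00 | 68.9 | 30.4 |
| epsilon | 8.00 | 85.2 | 13.6 |
| epsilon | 10.0 | 92.6 | 6.8 |
| epsilon | 12.0 | 96.5 | 4.8 |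
| delta | 4.00 | 17.8 | 81.0 |
| delta | 10.0 | 44.2 | 55.7 |
| delta | 20.0 | 72.5 | 26.7 |
| delta | 30.0 | 87.4 | 11.0 |
| delta | 40.0 | 94.7 | 4.1 |

(scatter of a reading: 1 percentage point)



* which flask leads in amount of target, in percent of the starting material charged ("all alike" within 1.5 percentage points) (Wednesday's / Saturday's / all alike)
* how much target is there at the end, in percent of the starting material charged: Wednesday's
* how much target is there at the end, in percent of the starting material charged: Saturday's

I reckon each half-time as if the decay were first order, from the reading nearest the half. Eta's 52.0% left at 15.0 h gives 15.9 h, and epsilon's 40.8% left at 4.00 h gives 3.09 h. Their added ligand differs too, but I read the whole gap as temperature, which gives an apparent activation energy of 61.6 kJ mol⁻¹. Carried down from eta, with the difference in added ligand again set aside, this gives 39.0 h for Wednesday's flask: that time, in which by this reckoning its starting material falls to half its charge, is what I carry. Saturday's flask gets 1.76 h.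

The ladder, from the shortest half-time to the longest, runs from Saturday's 1.76 h through epsilon's 3.09 h, delta's 11.8 h and eta's 15.9 h to Wednesday's 39.0 h. Delta, with half the starting material and a different charge of added ligand, sits below eta, so I kept it out of the temperature reckoning. Saturday's flask fits 22.7 half-times, so nearly all of its starting material reacts. Wednesday's fits 1.03, which leaves 49.1% and makes 50.9% target.

The forecast, which departs from my first-order count, names Saturday's, with 51% (42% to 60%) for Wednesday's and 99% (95% to 100%) for Saturday's, reasoning that “the order in starting material is below one”.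

The flasks give 46.9% for Wednesday's and >99.9% for Saturday's, so Saturday's leads. Eta without its scatter holds 88.1% target at the time of its last reading; with only the temperature changed to Wednesday's it holds 49.4%, and with only the added ligand changed to Wednesday's it holds 84.9%. Wednesday's 53% left at 40.0 h corresponds, counted as first order, to a half-time of 43.2 h, longer than my 39.0 h.

    free catalyst + added ligand ⇌ idle complex, settled at all times (K = 160 M⁻¹, ΔH = 9.00 kJ mol⁻¹)
    partner + free catalyst → catalyst intermediate A (k = 2.00 M⁻¹ min⁻¹, Ea = 56.0 kJ mol⁻¹)
    catalyst intermediate A → released group + catalyst intermediate B (k = 1.69 min⁻¹, Ea = 60.0 kJ mol⁻¹)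
    catalyst intermediate B → catalyst intermediate C (k = 3.77 min⁻¹, Ea = 75.0 kJ mol⁻¹)
    starting material + catalyst intermediate C → catalyst intermediate D (k = 0.278 M⁻¹ min⁻¹, Ea = 61.0 kJ mol⁻¹)
    catalyst intermediate D → free catalyst + target (k = 0.0375 min⁻¹, Ea = 70.0 kJ mol⁻¹)
    (constants at −20 °C)

For the neighbour of Wednesday's flask with 4.40 mM of free catalyst, I shorten 39.0 h in proportion to the catalyst charge, to 23.0 h, and 1.74 half-times leave 30.0% of the starting material. The computed flask has 30% left and 69.4% target.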